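**Retrosynthetic overview**

1. Numbering (germacrane): ring A is the ten-membered carbocycle C1(=O)–C2–C3–C4(CH3)=C5–C6(O)–C7–C8(O-angeloyl)–C9–C10(CH3); ring B is the butenolide O6–C12(=O)–C11(C13H2OAc)=C7–C6. The last operations are C13–Cl → C13–OAc and epoxidation of the (E)-C4=C5 bond from the ring periphery.
2. Key disconnection C11–C12 (together with O6–C12): ring B comes from CO, chloride and a macrocyclic 2,3-allenol (C6–OH, C7=C11=C13H2) by PdCl2/CuCl2 chlorocyclocarbonylation. The enabling feature is that the carbinol carbon C6 sits directly on C7 of the tetrasubstituted C7=C11 alkene, whose C11 carries both the lactone carbonyl C12 and the heteroatom-bearing C13; the array C6(O)–C7=C11–C13(X) is therefore an allenyl carbinol plus one CO, and the other oxygen next to C7 (O8) is already acylated.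
3. Ring A: C7–C8 by intramolecular CrCl2 Barbier allenylation (SE2') of a C13 propargylic bromide onto the C8 aldehyde, which makes the ring, the exocyclic allene and the C8 carbinol in one step.
4. Open chain: C6–C7 by zinc–ProPhenol alkynylation of an (E)-enal (sets C6), C1–C2 by Weinreb amide/Grignard coupling, C10 by Evans allylation (the only auxiliary-derived stereocentre; C8, C4 and C5 are relayed by substrate control).
5. Order of ring formation: ring A (step 16), ring B (step 19), oxirane (step 21).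

Key step: step 19

Remark 1: the 2-methylbut-2-enoate is read as drawn, (Z) (angelate); atom labels C1–C13 in the text and the descriptors (4R,5R,6S,8S,10R) of the target follow the germacrane numbering given above.
Remark 2: in step 11 the (S,S)-ProPhenol ligand is assumed to deliver the alkynyl group to the Si face of the enal; if the sense is opposite, the (R,R)-ligand is used with no other change.

**Route**

Step 1
Reactants: 1 tert-butyl(but-3-yn-1-yloxy)dimethylsilane
Product: 4 (E)-5-[(tert-butyldimethylsilyl)oxy]-3-methylpent-2-en-1-ol, via alkenylalane 2 (not isolated), via lithium alanate 3 (not isolated)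
Conditions: Me3Al, Cp2ZrCl2 (cat.), CH2Cl2, 0 °C → rt; then n-BuLi, THF, −78 °C; (CH2O)n, → rt
Reagents that add atoms: trimethylaluminium C[Al](C)C; paraformaldehyde (as formaldehyde) C=O
Why: Negishi zirconium-catalysed carboalumination adds CH3–Al syn across the terminal alkyne with the methyl on the internal carbon, and the derived alanate attacks formaldehyde with retention at the alkenyl carbon, so the (E)-trisubstituted alkene (later C4=C5 with its methyl) should form as one isomer.

Step 2
Reactants: 4 (E)-5-[(tert-butyldimethylsilyl)oxy]-3-methylpent-2-en-1-ol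
Product: 6 tert-butyl{[(E)-5-[(4-methoxybenzyl)oxy]-3-methylpent-3-en-1-yl]oxy}dimethylsilane, via sodium alkoxide 5 (not isolated)
Conditions: NaH, 4-methoxybenzyl chloride, Bu4NI (cat.), THF–DMF, 0 °C → rt
Reagents that add atoms: 4-methoxybenzyl chloride COc1ccc(CCl)cc1
Why: Williamson etherification of the primary allylic alkoxide with a benzylic chloride, to which the silyl ether is inert.

Step 3
Reactants: 6 tert-butyl{[(E)-5-[(4-methoxybenzyl)oxy]-3-methylpent-3-en-1-yl]oxy}dimethylsilane
Product: 7 (E)-5-[(4-methoxybenzyl)oxy]-3-methylpent-3-en-1-ol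
Conditions: Bu4NF, THF, 0 °C → rt
Reagents that add atoms: none
Why: Fluoride-mediated cleavage of the primary silyl ether, driven by Si–F bond formation, leaves the benzyl-type ether and the alkene untouched.

Step 4
Reactants: 7 (E)-5-[(4-methoxybenzyl)oxy]-3-methylpent-3-en-1-ol
Product: 8 1-({[(E)-5-bromo-3-methylpent-2-en-1-yl]oxy}methyl)-4-methoxybenzene
Conditions: CBr4, PPh3, CH2Cl2, 0 °C
Reagents that add atoms: tetrabromomethane BrC(Br)(Br)Br
Why: Appel bromination converts the primary homoallylic alcohol into the bromide by SN2 displacement of the oxyphosphonium group under neutral conditions.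

Step 5
Reactants: 9 (S)-4-benzyl-3-propanoyl-1,3-oxazolidin-2-one; 10 3-iodoprop-1-ene (allyl iodide)
Product: 12 (S)-4-benzyl-3-[(R)-2-methylpent-4-enoyl]-1,3-oxazolidin-2-one, via sodium enolate 11 (not isolated)
Conditions: NaN(SiMe3)2, THF, −78 °C; then 10, −78 → −45 °C
Reagents that add atoms: none
Why: Evans asymmetric alkylation, in which the chelated sodium (Z)-enolate is allylated on the face opposite to the benzyl group, sets the (R)-configured methyl-bearing carbon that becomes C10.

Step 6
Reactants: 12 (S)-4-benzyl-3-[(R)-2-methylpent-4-enoyl]-1,3-oxazolidin-2-one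
Product: 13 (R)-N-methoxy-N,2-dimethylpent-4-enamide
Conditions: MeNHOMe·HCl, AlMe3, CH2Cl2, 0 °C → rt
Reagents that add atoms: N,O-dimethylhydroxylamine hydrochloride Cl.CNOC
Why: Weinreb aminolysis of the exocyclic imide carbonyl by the aluminium amide made from AlMe3 and the amine hydrochloride releases the auxiliary without epimerising the α-stereocentre.

Step 7
Reactants: 13 (R)-N-methoxy-N,2-dimethylpent-4-enamide
Product: 15 (R)-N,4,4-trimethoxy-N,2-dimethylbutanamide, via aldehyde 14 (not isolated)
Conditions: O3, CH2Cl2–MeOH, −78 °C; Me2S, → rt; then HC(OMe)3, TsOH·H2O (cat.), MeOH, rt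
Reagents that add atoms: trimethyl orthoformate COC(OC)OC
Why: Ozonolysis with reductive work-up cleaves the only alkene to the aldehyde (C8), which is masked in the same flask by acid-catalysed acetalisation so that it survives the organometallic steps.

Step 8
Reactants: 8 1-({[(E)-5-bromo-3-methylpent-2-en-1-yl]oxy}methyl)-4-methoxybenzene; 15 (R)-N,4,4-trimethoxy-N,2-dimethylbutanamide
Product: 17 (3R,7E)-1,1-dimethoxy-9-[(4-methoxybenzyl)oxy]-3,7-dimethylnon-7-en-4-one, via Grignard reagent 16 (not isolated)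
Conditions: Mg, THF, rt → 40 °C; then 15, THF, 0 °C; aq. NH4Cl
Reagents that add atoms: none
Why: Grignard addition to the N-methoxy-N-methylamide (Weinreb ketone synthesis) stops at the ketone stage and forms the C1–C2 bond without touching the acetal or the α-stereocentre.

Step 9
Reactants: 17 (3R,7E)-1,1-dimethoxy-9-[(4-methoxybenzyl)oxy]-3,7-dimethylnon-7-en-4-one
Product: 18 (3R,7E)-9-hydroxy-1,1-dimethoxy-3,7-dimethylnon-7-en-4-one
Conditions: DDQ, CH2Cl2–pH 7 buffer, 0 °C
Reagents that add atoms: none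
Why: Oxidative cleavage of the 4-methoxybenzyl ether by DDQ (benzylic hydride abstraction, then hydrolysis) frees the allylic alcohol while acetal and ketone are inert under the buffered conditions.

Step 10
Reactants: 18 (3R,7E)-9-hydroxy-1,1-dimethoxy-3,7-dimethylnon-7-en-4-one
Product: 19 (2E,7R)-9,9-dimethoxy-3,7-dimethyl-6-oxonon-2-enal
Conditions: MnO2, CH2Cl2, rt
Reagents that add atoms: none
Why: MnO2 oxidises the allylic alcohol selectively to the (E)-enal (C6) without alkene isomerisation or epimerisation next to the ketone.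

Step 11
Reactants: 19 (2E,7R)-9,9-dimethoxy-3,7-dimethyl-6-oxonon-2-enal; 20 tert-butyldimethyl(prop-2-yn-1-yloxy)silane
Product: 22 (3R,7E,9R)-12-[(tert-butyldimethylsilyl)oxy]-9-hydroxy-1,1-dimethoxy-3,7-dimethyldodec-7-en-10-yn-4-one, via alkynylzinc 21 (not isolated)
Conditions: Me2Zn, (S,S)-2,6-bis{[2-(hydroxydiphenylmethyl)pyrrolidin-1-yl]methyl}-4-methylphenol [(S,S)-ProPhenol, cat.], Ph3P=O (cat.), toluene, 0–4 °C
Reagents that add atoms: none
Why: Zinc–ProPhenol catalysed asymmetric alkynylation of an α,β-unsaturated aldehyde, in which the dinuclear zinc catalyst delivers the alkynylzinc to the Si face under reagent control, should set the C6 carbinol as (R) in this compound and leave the less electrophilic ketone alone.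

Step 12
Reactants: 22 (3R,7E,9R)-12-[(tert-butyldimethylsilyl)oxy]-9-hydroxy-1,1-dimethoxy-3,7-dimethyldodec-7-en-10-yn-4-one
Product: 23 (3R,7E,9R)-9,12-bis[(tert-butyldimethylsilyl)oxy]-1,1-dimethoxy-3,7-dimethyldodec-7-en-10-yn-4-one
Conditions: tert-butyldimethylsilyl chloride, imidazole, DMF, rt
Reagents that add atoms: tert-butyldimethylsilyl chloride CC(C)(C)[Si](C)(C)Cl
Why: Imidazole-promoted silylation protects O6 as a non-leaving silyl ether for the organochromium step and keeps it distinct from O8 later.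

Step 13
Reactants: 23 (3R,7E,9R)-9,12-bis[(tert-butyldimethylsilyl)oxy]-1,1-dimethoxy-3,7-dimethyldodec-7-en-10-yn-4-one
Product: 24 (3R,7E,9R)-9-[(tert-butyldimethylsilyl)oxy]-12-hydroxy-1,1-dimethoxy-3,7-dimethyldodec-7-en-10-yn-4-one
Conditions: HF·pyridine, pyridine, THF, 0 °C
Reagents that add atoms: none
Why: Buffered HF·pyridine desilylation discriminates on steric grounds and should cleave the unhindered primary propargylic silyl ether well before the secondary one, while the acetal tolerates the buffered medium.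

Step 14
Reactants: 24 (3R,7E,9R)-9-[(tert-butyldimethylsilyl)oxy]-12-hydroxy-1,1-dimethoxy-3,7-dimethyldodec-7-en-10-yn-4-one
Product: 25 (3R,7E,9R)-12-bromo-9-[(tert-butyldimethylsilyl)oxy]-1,1-dimethoxy-3,7-dimethyldodec-7-en-10-yn-4-one
Conditions: CBr4, PPh3, CH2Cl2, 0 °C
Reagents that add atoms: tetrabromomethane BrC(Br)(Br)Br
Why: Appel bromination of the primary propargylic alcohol is fast at 0 °C and is run before the aldehyde is unmasked, so no dibromo-olefination can compete.

Step 15
Reactants: 25 (3R,7E,9R)-12-bromo-9-[(tert-butyldimethylsilyl)oxy]-1,1-dimethoxy-3,7-dimethyldodec-7-en-10-yn-4-one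
Product: 26 (3R,7E,9R)-12-bromo-9-[(tert-butyldimethylsilyl)oxy]-3,7-dimethyl-4-oxododec-7-en-10-ynal
Conditions: pyridinium 4-toluenesulfonate (cat.), acetone–H2O, 50 °C
Reagents that add atoms: water O
Why: Mild acid-catalysed hydrolysis of the dimethyl acetal frees the C8 aldehyde under conditions that the secondary silyl ether, the bromide and the ketone should survive.

Step 16
Reactants: 26 (3R,7E,9R)-12-bromo-9-[(tert-butyldimethylsilyl)oxy]-3,7-dimethyl-4-oxododec-7-en-10-ynal
Product: 28 (4E,6R,8S,10R)-6-[(tert-butyldimethylsilyl)oxy]-7-ethenylidene-8-hydroxy-4,10-dimethylcyclodec-4-en-1-one, via propargylchromium dichloride 27 (not isolated)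
Conditions: CrCl2 (8 equiv), THF, 2 mM, slow addition of 26, rt
Reagents that add atoms: none
Why: Nozaki–Hiyama-type Barbier allenylation, in which CrCl2 turns the propargylic bromide into a propargylchromium species that adds to the aldehyde through its γ-carbon C7 (SE2', six-centre transition state, as known for 1-bromo-2-alkynes), should close the ten-membered ring as the chromium Barbier closures of allylic halides do; the C8 carbinol should form cis to the C6 silyloxy and C10 methyl groups because all three can sit pseudo-equatorially on the periphery of the forming ring, and the ketone cannot compete because it would require a seven-membered ring containing the (E)-alkene.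

Step 17
Reactants: 28 (4E,6R,8S,10R)-6-[(tert-butyldimethylsilyl)oxy]-7-ethenylidene-8-hydroxy-4,10-dimethylcyclodec-4-en-1-one; 29 angelic acid [(Z)-2-methylbut-2-enoic acid]
Product: 31 (1S,3R,4E,9R)-3-[(tert-butyldimethylsilyl)oxy]-2-ethenylidene-5,9-dimethyl-8-oxocyclodec-4-en-1-yl (Z)-2-methylbut-2-enoate, via mixed anhydride 30 (not isolated)
Conditions: 29, 2,4,6-trichlorobenzoyl chloride, Et3N, toluene, rt; then 28, 80 °C
Reagents that add atoms: none
Why: Yamaguchi-type esterification through the mixed anhydride without a nucleophilic catalyst acylates O8 at the less hindered angeloyl carbonyl and avoids the addition–elimination isomerisation of angelate to tiglate; it is placed here so that O6 alone is free in the carbonylation.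

Step 18
Reactants: 31 (1S,3R,4E,9R)-3-[(tert-butyldimethylsilyl)oxy]-2-ethenylidene-5,9-dimethyl-8-oxocyclodec-4-en-1-yl (Z)-2-methylbut-2-enoate
Product: 32 (1S,3R,4E,9R)-2-ethenylidene-3-hydroxy-5,9-dimethyl-8-oxocyclodec-4-en-1-yl (Z)-2-methylbut-2-enoate
Conditions: HF·pyridine, THF, 0 °C → rt
Reagents that add atoms: none
Why: Acidic fluoride desilylation frees O6 without the basic conditions that could move the angeloyl group from O8 to O6.

Step 19
Reactants: 32 (1S,3R,4E,9R)-2-ethenylidene-3-hydroxy-5,9-dimethyl-8-oxocyclodec-4-en-1-yl (Z)-2-methylbut-2-enoate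
Product: 33 (4S,6R,10E,11aR)-3-(chloromethyl)-6,10-dimethyl-2,7-dioxo-2,4,5,6,7,8,9,11a-octahydrocyclodeca[b]furan-4-yl (Z)-2-methylbut-2-enoate
Conditions: PdCl2 (5 mol%), CuCl2 (3 equiv), CO (1 atm), propylene oxide (5 equiv), THF, rt
Reagents that add atoms: carbon monoxide [C-]#[O+]; copper dichloride Cl[Cu]Cl
Why: PdCl2, the C6 hydroxyl and CO give an alkoxycarbonylpalladium chloride (O6–C12(=O)–Pd) that inserts the neighbouring allene so that C12 is delivered to the central carbon C11, forming the C11–C12 bond and a π-allylpalladium unit over C7–C11–C13; chloride transfer from CuCl2 to the terminus C13 releases the 3-(chloromethyl)butenolide and zerovalent palladium, which CuCl2 returns to divalent palladium while propylene oxide takes up the HCl. The closest known reaction is the PdCl2/CuCl2 chlorocyclocarbonylation of 2,3-allenols to 3-chloromethyl-2(5H)-furanones, applied here to a 2-substituted, ring-embedded allenol. Ring B is closed by acylpalladation of the central allene carbon, a five-membered closure that is exo with respect to the C11=C13 π-bond and leaves C7=C11 endocyclic. No new stereocentre is formed: the C6–O bond is never broken, and the position of the tetrasubstituted alkene is fixed by chloride attack at C13. The step needs O6 over O8 (secured because O8 is already the angelate), C13 over C7 for the chloride (C7 is a fully substituted ring carbon and attack at C13 gives the conjugated lactone), and carbonylation over 5-endo oxypalladation or reaction at the C4=C5 alkene (the CO atmosphere and the stronger binding of the allene to divalent palladium should secure this). In one operation it brings in C12 and builds ring B, the C7=C11 alkene and the C13 leaving group from a monocyclic precursor.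

Step 20
Reactants: 33 (4S,6R,10E,11aR)-3-(chloromethyl)-6,10-dimethyl-2,7-dioxo-2,4,5,6,7,8,9,11a-octahydrocyclodeca[b]furan-4-yl (Z)-2-methylbut-2-enoate
Product: 34 (4S,6R,10E,11aR)-3-(acetoxymethyl)-6,10-dimethyl-2,7-dioxo-2,4,5,6,7,8,9,11a-octahydrocyclodeca[b]furan-4-yl (Z)-2-methylbut-2-enoate
Conditions: KOAc, 18-crown-6 (cat.), MeCN, 40 °C
Reagents that add atoms: potassium acetate CC(=O)[O-].[K+]
Why: SN2 displacement of the primary allylic chloride by acetate should be clean because the SN2' position C7 is fully substituted and acetate is too weak a base to disturb the lactone or the angelate.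

Step 21
Reactants: 34 (4S,6R,10E,11aR)-3-(acetoxymethyl)-6,10-dimethyl-2,7-dioxo-2,4,5,6,7,8,9,11a-octahydrocyclodeca[b]furan-4-yl (Z)-2-methylbut-2-enoate
Product: 35 (4R,5R,6S,8S,10R)-13-acetoxy-8-[(Z)-2-methylbut-2-enoyloxy]-4,5-epoxy-1-oxogermacr-7(11)-en-12,6-olide (target, germacrane numbering)
Conditions: dimethyldioxirane (1.1 equiv), acetone, −20 → 0 °C
Reagents that add atoms: dimethyldioxirane CC1(C)OO1
Why: Dimethyldioxirane epoxidation under neutral conditions is selective for the only electron-rich alkene and should attack the peripheral face of the (E)-C4=C5 bond in the conformer in which H6 eclipses the alkene (A(1,3) strain with the C4 methyl), that is syn to O6, which gives the trans (4R,5R)-oxirane.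

**Compound list**

1 | tert-butyl(but-3-yn-1-yloxy)dimethylsilane | C#CCCO[Si](C)(C)C(C)(C)C | starting material
2 | {(E)-4-[(tert-butyldimethylsilyl)oxy]-2-methylbut-1-en-1-yl}dimethylalane | C[Al](C)/C=C(C)/CCO[Si](C)(C)C(C)(C)C | intermediate
3 | lithium butyl{(E)-4-[(tert-butyldimethylsilyl)oxy]-2-methylbut-1-en-1-yl}dimethylalanate | [Li+].CCCC[Al-](C)(C)/C=C(C)/CCO[Si](C)(C)C(C)(C)C | intermediate
4 | (E)-5-[(tert-butyldimethylsilyl)oxy]-3-methylpent-2-en-1-ol | OC/C=C(C)/CCO[Si](C)(C)C(C)(C)C | intermediate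
5 | sodium (E)-5-[(tert-butyldimethylsilyl)oxy]-3-methylpent-2-en-1-olate | [Na+].[O-]C/C=C(C)/CCO[Si](C)(C)C(C)(C)C | intermediate
6 | tert-butyl{[(E)-5-[(4-methoxybenzyl)oxy]-3-methylpent-3-en-1-yl]oxy}dimethylsilane | COc1ccc(COC/C=C(C)/CCO[Si](C)(C)C(C)(C)C)cc1 | intermediate
7 | (E)-5-[(4-methoxybenzyl)oxy]-3-methylpent-3-en-1-ol | COc1ccc(COC/C=C(C)/CCO)cc1 | intermediate
8 | 1-({[(E)-5-bromo-3-methylpent-2-en-1-yl]oxy}methyl)-4-methoxybenzene | COc1ccc(COC/C=C(C)/CCBr)cc1 | intermediate
9 | (S)-4-benzyl-3-propanoyl-1,3-oxazolidin-2-one | CCC(=O)N1[C@@H](Cc2ccccc2)COC1=O | starting material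
10 | 3-iodoprop-1-ene (allyl iodide) | C=CCI | starting material
11 | sodium (Z)-1-[(S)-4-benzyl-2-oxo-1,3-oxazolidin-3-yl]prop-1-en-1-olate | [Na+].C/C=C(\[O-])N1[C@@H](Cc2ccccc2)COC1=O | intermediate
12 | (S)-4-benzyl-3-[(R)-2-methylpent-4-enoyl]-1,3-oxazolidin-2-one | C=CC[C@@H](C)C(=O)N1[C@@H](Cc2ccccc2)COC1=O | intermediate
13 | (R)-N-methoxy-N,2-dimethylpent-4-enamide | C=CC[C@@H](C)C(=O)N(C)OC | intermediate
14 | (R)-N-methoxy-N,2-dimethyl-4-oxobutanamide | O=CC[C@@H](C)C(=O)N(C)OC | intermediate
15 | (R)-N,4,4-trimethoxy-N,2-dimethylbutanamide | COC(OC)C[C@@H](C)C(=O)N(C)OC | intermediate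
16 | {(E)-5-[(4-methoxybenzyl)oxy]-3-methylpent-3-en-1-yl}magnesium bromide | COc1ccc(COC/C=C(C)/CC[Mg]Br)cc1 | intermediate
17 | (3R,7E)-1,1-dimethoxy-9-[(4-methoxybenzyl)oxy]-3,7-dimethylnon-7-en-4-one | COC(OC)C[C@@H](C)C(=O)CC/C(C)=C/COCc1ccc(OC)cc1 | intermediate
18 | (3R,7E)-9-hydroxy-1,1-dimethoxy-3,7-dimethylnon-7-en-4-one | COC(OC)C[C@@H](C)C(=O)CC/C(C)=C/CO | intermediate
19 | (2E,7R)-9,9-dimethoxy-3,7-dimethyl-6-oxonon-2-enal | COC(OC)C[C@@H](C)C(=O)CC/C(C)=C/C=O | intermediate
20 | tert-butyldimethyl(prop-2-yn-1-yloxy)silane | C#CCO[Si](C)(C)C(C)(C)C | starting material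
21 | {3-[(tert-butyldimethylsilyl)oxy]prop-1-yn-1-yl}(methyl)zinc | C[Zn]C#CCO[Si](C)(C)C(C)(C)C | intermediate
22 | (3R,7E,9R)-12-[(tert-butyldimethylsilyl)oxy]-9-hydroxy-1,1-dimethoxy-3,7-dimethyldodec-7-en-10-yn-4-one | COC(OC)C[C@@H](C)C(=O)CC/C(C)=C/[C@@H](O)C#CCO[Si](C)(C)C(C)(C)C | intermediate
23 | (3R,7E,9R)-9,12-bis[(tert-butyldimethylsilyl)oxy]-1,1-dimethoxy-3,7-dimethyldodec-7-en-10-yn-4-one | COC(OC)C[C@@H](C)C(=O)CC/C(C)=C/[C@@H](O[Si](C)(C)C(C)(C)C)C#CCO[Si](C)(C)C(C)(C)C | intermediate
24 | (3R,7E,9R)-9-[(tert-butyldimethylsilyl)oxy]-12-hydroxy-1,1-dimethoxy-3,7-dimethyldodec-7-en-10-yn-4-one | COC(OC)C[C@@H](C)C(=O)CC/C(C)=C/[C@@H](O[Si](C)(C)C(C)(C)C)C#CCO | intermediate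
25 | (3R,7E,9R)-12-bromo-9-[(tert-butyldimethylsilyl)oxy]-1,1-dimethoxy-3,7-dimethyldodec-7-en-10-yn-4-one | COC(OC)C[C@@H](C)C(=O)CC/C(C)=C/[C@@H](O[Si](C)(C)C(C)(C)C)C#CCBr | intermediate
26 | (3R,7E,9R)-12-bromo-9-[(tert-butyldimethylsilyl)oxy]-3,7-dimethyl-4-oxododec-7-en-10-ynal | O=CC[C@@H](C)C(=O)CC/C(C)=C/[C@@H](O[Si](C)(C)C(C)(C)C)C#CCBr | intermediate
27 | dichloro{(4R,5E,10R)-4-[(tert-butyldimethylsilyl)oxy]-6,10-dimethyl-9,12-dioxododec-5-en-2-yn-1-yl}chromium | O=CC[C@@H](C)C(=O)CC/C(C)=C/[C@@H](O[Si](C)(C)C(C)(C)C)C#CC[Cr](Cl)Cl | intermediate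
28 | (4E,6R,8S,10R)-6-[(tert-butyldimethylsilyl)oxy]-7-ethenylidene-8-hydroxy-4,10-dimethylcyclodec-4-en-1-one | O[C@H]1C[C@@H](C)C(=O)CC/C(C)=C/[C@@H](O[Si](C)(C)C(C)(C)C)C1=C=C | intermediate
29 | angelic acid [(Z)-2-methylbut-2-enoic acid] | C/C=C(/C)C(=O)O | starting material
30 | (Z)-2-methylbut-2-enoic 2,4,6-trichlorobenzoic anhydride | C/C=C(/C)C(=O)OC(=O)c1c(Cl)cc(Cl)cc1Cl | intermediate
31 | (1S,3R,4E,9R)-3-[(tert-butyldimethylsilyl)oxy]-2-ethenylidene-5,9-dimethyl-8-oxocyclodec-4-en-1-yl (Z)-2-methylbut-2-enoate | C/C=C(/C)C(=O)O[C@H]1C[C@@H](C)C(=O)CC/C(C)=C/[C@@H](O[Si](C)(C)C(C)(C)C)C1=C=C | intermediate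
32 | (1S,3R,4E,9R)-2-ethenylidene-3-hydroxy-5,9-dimethyl-8-oxocyclodec-4-en-1-yl (Z)-2-methylbut-2-enoate | C/C=C(/C)C(=O)O[C@H]1C[C@@H](C)C(=O)CC/C(C)=C/[C@@H](O)C1=C=C | intermediate
33 | (4S,6R,10E,11aR)-3-(chloromethyl)-6,10-dimethyl-2,7-dioxo-2,4,5,6,7,8,9,11a-octahydrocyclodeca[b]furan-4-yl (Z)-2-methylbut-2-enoate | C/C=C(/C)C(=O)O[C@H]1C[C@@H](C)C(=O)CC/C(C)=C/[C@H]2OC(=O)C(CCl)=C12 | intermediate
34 | (4S,6R,10E,11aR)-3-(acetoxymethyl)-6,10-dimethyl-2,7-dioxo-2,4,5,6,7,8,9,11a-octahydrocyclodeca[b]furan-4-yl (Z)-2-methylbut-2-enoate | C/C=C(/C)C(=O)O[C@H]1C[C@@H](C)C(=O)CC/C(C)=C/[C@H]2OC(=O)C(COC(C)=O)=C12 | intermediate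
35 | (4R,5R,6S,8S,10R)-13-acetoxy-8-[(Z)-2-methylbut-2-enoyloxy]-4,5-epoxy-1-oxogermacr-7(11)-en-12,6-olide (germacrane numbering) | C/C=C(/C)C(=O)O[C@H]1C[C@@H](C)C(=O)CC[C@@]2(C)O[C@@H]2[C@H]2OC(=O)C(COC(C)=O)=C12 | target

**Step count and risks**

Total step count: 21. Longest linear sequence: 18 steps (steps 1–4 and 8–21, from 1).

Steps most likely to fail:

Step 16. The ring closure may show poor facial selectivity at the C8 aldehyde (attack on the other carbonyl face) and, to a lesser degree, bond formation through C13 instead of C7. The fallback moves the stereochemical burden from the addition to an SN2 inversion. It sets out from 26 as before; the epimeric alcohol that the cyclisation then delivers, (4E,6R,8R,10R)-6-[(tert-butyldimethylsilyl)oxy]-7-ethenylidene-8-hydroxy-4,10-dimethylcyclodec-4-en-1-one F1, is esterified with angelic acid 29 under Mitsunobu conditions (PPh3, diisopropyl azodicarboxylate, toluene, 0 °C). This should give the angelate with inversion at C8, so the route is rejoined at 31; any 28 formed alongside still passes through step 17.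

Step 19. The carbonylation may lose to 5-endo oxypalladation of the allenol (cycloisomerisation to a 2,5-dihydrofuran), to chloride delivery at C7, or to ionisation of the doubly activated C6–O bond by the acid and CuCl2. The fallback accepts the 5-endo mode and builds the lactone carbonyl from the allene terminus instead of CO. It sets out from 32: N-iodosuccinimide (CH2Cl2, 0 °C) should give the iodoetherification product (4S,6R,10E,11aR)-3-iodo-6,10-dimethyl-7-oxo-2,4,5,6,7,8,9,11a-octahydrocyclodeca[b]furan-4-yl (Z)-2-methylbut-2-enoate F2, in which O6 is bonded to the former allene terminus and iodine sits on the central carbon. Oxidation of the ring O–CH2 group (CrO3, 3,5-dimethylpyrazole, CH2Cl2, −20 °C) should give the α-iodobutenolide (4S,6R,10E,11aR)-3-iodo-6,10-dimethyl-2,7-dioxo-2,4,5,6,7,8,9,11a-octahydrocyclodeca[b]furan-4-yl (Z)-2-methylbut-2-enoate F3. Stille coupling of F3 with (tributylstannyl)methyl acetate (Pd(PPh3)4, CuI, DMF, 50 °C) introduces the acetoxymethyl carbon and comes back to the route at 34.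

Step 21. The oxidant may show poor facial selectivity on the lactone-fused ring, or lose chemoselectivity toward the angelate alkene. The fallback epoxidises earlier under hydroxyl direction. It sets out from 32: VO(acac)2 (cat.), t-BuOOH, CH2Cl2, 0 °C should deliver oxygen syn to the C6 hydroxyl (threo, A(1,3) control) and give the (4R,5R)-4,5-epoxide of allenol 32 F4. The conditions of step 19 then convert F4 into the (4R,5R)-4,5-epoxide of chloromethyl butenolide 33 F5, and the conditions of step 20 convert F5 into the target, so the route is rejoined at 35.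

Further compounds
F1 | step 16 | (4E,6R,8R,10R)-6-[(tert-butyldimethylsilyl)oxy]-7-ethenylidene-8-hydroxy-4,10-dimethylcyclodec-4-en-1-one | O[C@@H]1C[C@@H](C)C(=O)CC/C(C)=C/[C@@H](O[Si](C)(C)C(C)(C)C)C1=C=C
F2 | step 19 | (4S,6R,10E,11aR)-3-iodo-6,10-dimethyl-7-oxo-2,4,5,6,7,8,9,11a-octahydrocyclodeca[b]furan-4-yl (Z)-2-methylbut-2-enoate | C/C=C(/C)C(=O)O[C@H]1C[C@@H](C)C(=O)CC/C(C)=C/[C@H]2OCC(I)=C12
F3 | step 19 | (4S,6R,10E,11aR)-3-iodo-6,10-dimethyl-2,7-dioxo-2,4,5,6,7,8,9,11a-octahydrocyclodeca[b]furan-4-yl (Z)-2-methylbut-2-enoate | C/C=C(/C)C(=O)O[C@H]1C[C@@H](C)C(=O)CC/C(C)=C/[C@H]2OC(=O)C(I)=C12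
F4 | step 21 | (4R,5R)-4,5-epoxide of allenol 32 (germacrane numbering; 6S,8S,10R) | C/C=C(/C)C(=O)O[C@H]1C[C@@H](C)C(=O)CC[C@@]2(C)O[C@@H]2[C@@H](O)C1=C=C
F5 | step 21 | (4R,5R)-4,5-epoxide of chloromethyl butenolide 33 (germacrane numbering; 6S,8S,10R) | C/C=C(/C)C(=O)O[C@H]1C[C@@H](C)C(=O)CC[C@@]2(C)O[C@@H]2[C@H]2OC(=O)C(CCl)=C12
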